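**Plan**
- Retrosynthesis: the C8 methacrylate is cut first (Mitsunobu, with inversion). Then C6–C7 and C11–C12 (together with O6–C12) are cut in one [2+2+1] transform to CO and an acyclic allenyl aldehyde. C1=C10 is cut last (aldol–dehydration) into aldehyde 11 (C1–C6, C15) and alkynyl lactone 16 (C7–C10, C14).
- Forward: 11 and 16 are joined; the lactone of 16, a temporary ring holding C14 and O8, is opened by reduction; the alkyne is homologated to the terminal allene (C11, C13). The key step then closes the ten-membered carbocycle and the α-methylene-γ-butyrolactone at once; esterification and desilylation finish.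
- Enabling feature: the lactone ring O6–C12(=O)–C11(=C13H2)–C7–C6 is the sum of an aldehyde C=O (C6), the C7=C11 bond of a 1,2-diene and CO. The ring-cis C1=C10 alkene pre-folds the eight-atom tether.
- Stereochemistry: C4 from an Evans allylation; C8 from a Noyori transfer hydrogenation; C6 and C7 relayed from C8 in the key step; C8 then inverted during esterification; C1=C10 geometry from the thermodynamic (E)-alkylidene lactone.

Key step: step 15

Assumption: germacrane numbering is used throughout (C1=C10 ring alkene, C6 lactone carbinol, C7 ring-fusion carbon, C8 ester carbinol, C11–C13 acrylate unit, C14/C15 hydroxymethyls). The key step is taken to add C6 to the allene face anti to the C8 silyloxy group; if the other face reacted, the enantiomeric catalyst in step 9 and a retentive acylation in step 17 would serve the same plan.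

**Route**

Step 1
Reactants: 1 methyl 4,4-dimethoxybutanoate
Product: 2 4,4-dimethoxybutanoic acid
Conditions: LiOH·H2O, THF/H2O, 0 °C to rt; then 1 M HCl to pH 4 at 0 °C
Reagents that add atoms: lithium hydroxide, [Li+].[OH-]
Why: Saponification of a methyl ester; the dimethyl acetal tolerates base and the brief cold acidification.

Step 2
Reactants: 2 4,4-dimethoxybutanoic acid; 3 (S)-4-benzyl-1,3-oxazolidin-2-one
Product: 5 (S)-4-benzyl-3-(4,4-dimethoxybutanoyl)-1,3-oxazolidin-2-one, via mixed pivalic anhydride 4 (not isolated)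
Conditions: PivCl, Et3N, THF, −20 °C; then 3, LiCl, −20 °C to rt
Reagents that add atoms: none
Why: N-acylation of the Evans auxiliary through the mixed anhydride, which should be attacked at the unhindered acyl carbon.

Step 3
Reactants: 5 (S)-4-benzyl-3-(4,4-dimethoxybutanoyl)-1,3-oxazolidin-2-one
Product: 6 (S)-4-benzyl-3-[(2S)-2-(2,2-dimethoxyethyl)pent-4-enoyl]-1,3-oxazolidin-2-one
Conditions: NaHMDS, THF, −78 °C; allyl iodide, −78 to −45 °C
Reagents that add atoms: allyl iodide, C=CCI
Why: Evans asymmetric alkylation; the chelated (Z)-sodium enolate should be allylated on the face opposite the benzyl group, which sets C4 (S).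

Step 4
Reactants: 6 (S)-4-benzyl-3-[(2S)-2-(2,2-dimethoxyethyl)pent-4-enoyl]-1,3-oxazolidin-2-one
Product: 7 (2S)-2-(2,2-dimethoxyethyl)pent-4-en-1-ol
Conditions: LiBH4, MeOH (1 equiv), Et2O, 0 °C
Reagents that add atoms: none
Why: Reductive cleavage of the imide by LiBH4 should give the primary alcohol (C15) and release the auxiliary without touching the acetal or epimerising C4.

Step 5
Reactants: 7 (2S)-2-(2,2-dimethoxyethyl)pent-4-en-1-ol
Product: 8 tert-butyl{[(2S)-2-(2,2-dimethoxyethyl)pent-4-en-1-yl]oxy}diphenylsilane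
Conditions: TBDPSCl, imidazole, DMF, rt
Reagents that add atoms: tert-butyldiphenylsilyl chloride, CC(C)(C)[Si](Cl)(c1ccccc1)c1ccccc1
Why: Silylation of a primary alcohol with a group that survives every later step up to the last.

Step 6
Reactants: 8 tert-butyl{[(2S)-2-(2,2-dimethoxyethyl)pent-4-en-1-yl]oxy}diphenylsilane
Product: 10 (4S)-4-[(tert-butyldiphenylsilyloxy)methyl]-6,6-dimethoxyhexan-1-ol, via B-alkyl-9-BBN adduct 9 (not isolated)
Conditions: 9-BBN, THF, 0 °C to rt; then 3 M NaOH, 30% H2O2, 0 °C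
Reagents that add atoms: hydrogen peroxide, OO
Why: Anti-Markovnikov hydroboration–oxidation of the terminal alkene; 9-BBN places boron on C1 and oxidation proceeds with retention.

Step 7
Reactants: 10 (4S)-4-[(tert-butyldiphenylsilyloxy)methyl]-6,6-dimethoxyhexan-1-ol
Product: 11 (4S)-4-[(tert-butyldiphenylsilyloxy)methyl]-6,6-dimethoxyhexanal
Conditions: Dess–Martin periodinane, NaHCO3, CH2Cl2, 0 °C to rt
Reagents that add atoms: none
Why: Dess–Martin oxidation of a primary alcohol; the bicarbonate buffer protects the acetal.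

Step 8
Reactants: 12 methyl 4-chloro-4-oxobutanoate; 13 bis(trimethylsilyl)acetylene
Product: 14 methyl 4-oxo-6-(trimethylsilyl)hex-5-ynoate
Conditions: AlCl3, CH2Cl2, 0 °C
Reagents that add atoms: none
Why: Friedel–Crafts-type ipso-acylation of the bis-silyl alkyne (β-silyl cation stabilisation) should give the silyl ynone.

Step 9
Reactants: 14 methyl 4-oxo-6-(trimethylsilyl)hex-5-ynoate
Product: 16 (5S)-5-[(trimethylsilyl)ethynyl]oxolan-2-one, via hydroxy ester 15 (not isolated)
Conditions: Ru[(S,S)-TsDPEN](p-cymene) (1 mol %), i-PrOH, rt; then TsOH·H2O (cat.), toluene, 40 °C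
Reagents that add atoms: none
Why: Noyori asymmetric transfer hydrogenation of an alkynyl ketone; the (S,S)-catalyst should give the (S)-propargylic alcohol (the alkynyl group takes the aryl role), which lactonises and so sets C8.

Step 10
Reactants: 16 (5S)-5-[(trimethylsilyl)ethynyl]oxolan-2-one; 11 (4S)-4-[(tert-butyldiphenylsilyloxy)methyl]-6,6-dimethoxyhexanal
Product: 19 (3E,5S)-3-{(4S)-4-[(tert-butyldiphenylsilyloxy)methyl]-6,6-dimethoxyhexylidene}-5-[(trimethylsilyl)ethynyl]oxolan-2-one, via aldol adduct 17 (not isolated), via mesylate 18 (not isolated)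
Conditions: LDA, THF, −78 °C, then 11; AcOH quench; crude: MsCl, Et3N, CH2Cl2, 0 °C; then DBU, rt
Reagents that add atoms: none
Why: Lactone-enolate aldol addition followed by mesylation and E1cB elimination; the thermodynamic (E)-alkylidene lactone places C2 cis to C9, which is the ring-cis geometry needed for C1=C10.

Step 11
Reactants: 19 (3E,5S)-3-{(4S)-4-[(tert-butyldiphenylsilyloxy)methyl]-6,6-dimethoxyhexylidene}-5-[(trimethylsilyl)ethynyl]oxolan-2-one
Product: 21 (2E,6S)-6-[(tert-butyldiphenylsilyloxy)methyl]-2-[(2S)-2-hydroxybut-3-yn-1-yl]-8,8-dimethoxyoct-2-en-1-ol, via C-silyl diol 20 (not isolated)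
Conditions: DIBAL-H, CH2Cl2, −78 to −20 °C; Rochelle salt; then K2CO3, MeOH, rt
Reagents that add atoms: none
Why: DIBAL 1,2-reduction of the unsaturated lactone should open the temporary ring to the C14/C8 diol; methanolysis then removes the alkynyl silyl group.

Step 12
Reactants: 21 (2E,6S)-6-[(tert-butyldiphenylsilyloxy)methyl]-2-[(2S)-2-hydroxybut-3-yn-1-yl]-8,8-dimethoxyoct-2-en-1-ol
Product: 23 (2E,6S)-6-[(tert-butyldiphenylsilyloxy)methyl]-2-[(2S)-2-hydroxypenta-3,4-dien-1-yl]-8,8-dimethoxyoct-2-en-1-ol, via propargylic amine 22 (not isolated)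
Conditions: (CH2O)n, CuI, Cy2NH, 1,4-dioxane, reflux
Reagents that add atoms: paraformaldehyde (as formaldehyde), C=O
Why: Crabbé homologation (Mannich reaction, then copper-mediated 1,5-hydride transfer) converts the terminal alkyne into the terminal allene and tolerates free hydroxyls; C8 is not touched.

Step 13
Reactants: 23 (2E,6S)-6-[(tert-butyldiphenylsilyloxy)methyl]-2-[(2S)-2-hydroxypenta-3,4-dien-1-yl]-8,8-dimethoxyoct-2-en-1-ol
Product: 25 (3S,6E,9S)-9-(tert-butyldimethylsilyloxy)-3,7-bis[(tert-butyldiphenylsilyloxy)methyl]-1,1-dimethoxydodeca-6,10,11-triene, via mono-silyl ether 24 (not isolated)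
Conditions: TBDPSCl (1.05 equiv), imidazole, DMF, 0 °C; then TBSCl, DMAP, rt to 40 °C
Reagents that add atoms: tert-butyldiphenylsilyl chloride, CC(C)(C)[Si](Cl)(c1ccccc1)c1ccccc1; tert-butyldimethylsilyl chloride, CC(C)(C)[Si](C)(C)Cl
Why: Sequential silylation; the bulky TBDPS chloride should take only the primary allylic hydroxyl (C14), and the secondary allenyl carbinol (C8) is then capped as its TBS ether.

Step 14
Reactants: 25 (3S,6E,9S)-9-(tert-butyldimethylsilyloxy)-3,7-bis[(tert-butyldiphenylsilyloxy)methyl]-1,1-dimethoxydodeca-6,10,11-triene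
Product: 26 (3S,6E,9S)-9-(tert-butyldimethylsilyloxy)-3,7-bis[(tert-butyldiphenylsilyloxy)methyl]dodeca-6,10,11-trienal
Conditions: PPTS (cat.), acetone/H2O, 40 °C
Reagents that add atoms: water, O
Why: Mild acid-catalysed acetal hydrolysis should free the C6 aldehyde while the TBS and TBDPS ethers remain.

Step 15
Reactants: 26 (3S,6E,9S)-9-(tert-butyldimethylsilyloxy)-3,7-bis[(tert-butyldiphenylsilyloxy)methyl]dodeca-6,10,11-trienal
Product: 27 (4S,6R,7S,8S)-8-(tert-butyldimethylsilyloxy)-14,15-bis(tert-butyldiphenylsilyloxy)germacra-1(10)E,11(13)-dien-12,6-olide (trans-fused lactone; C8 epimeric to the target)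
Conditions: Ru3(CO)12 (5 mol %), CO (20 atm), 1,4-dioxane (1 mM), 120 °C
Reagents that add atoms: carbon monoxide, [C-]#[O+]
Why: Proposed new method: Ru(0) should bind the C6 aldehyde and the internal C7=C11 bond of the 1,2-diene and couple them oxidatively to an oxaruthenacyclopentane (C6–C7), CO then inserts into the Ru–C11 bond (C11–C12) and C–O reductive elimination closes O6–C12, i.e. an allenic hetero-Pauson–Khand [2+2+1]. The closest known reaction type is the Ru3(CO)12- or Mo(CO)6-mediated cyclocarbonylation of allenyl aldehydes to bicyclic α-methylene-γ-butyrolactones, shown with three- and four-atom tethers and extended here to an eight-atom tether. The ten-membered carbocycle closes by union of C6 and C7 in the oxidative coupling (exo at both π-bonds, since O6 and C11 stay outside the carbocycle, with the ring-cis C1=C10 alkene as the turn), and the five-membered lactone closes by migratory insertion and reductive elimination at the metal. C7 should be set by bond formation on the allene face anti to the C8 silyloxy group with H8 eclipsing the cumulene (allylic-ether steric model), and C6 by the trans placement of C5 and C8 on the metallacycle, which avoids their eclipsing and gives the trans ring fusion, so both centres are relayed from C8. The step needs the internal allene bond to react rather than the terminal one, the aldehyde/allene pair rather than the trisubstituted alkene, and ring closure rather than oligomerisation; these rest on the exo-methylene outcome known for allenyl aldehydes, on the inertness of trisubstituted alkenes to Ru carbonyls, and on the 1 mM concentration.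

Step 16
Reactants: 27 (4S,6R,7S,8S)-8-(tert-butyldimethylsilyloxy)-14,15-bis(tert-butyldiphenylsilyloxy)germacra-1(10)E,11(13)-dien-12,6-olide
Product: 28 (4S,6R,7R,8S)-14,15-bis(tert-butyldiphenylsilyloxy)-8-hydroxygermacra-1(10)E,11(13)-dien-12,6-olide
Conditions: HF·pyridine, pyridine, THF, 0 °C
Reagents that add atoms: none
Why: Buffered acidic fluoride should cleave the secondary TBS ether well before the two primary TBDPS ethers (selective desilylation).

Step 17
Reactants: 28 (4S,6R,7R,8S)-14,15-bis(tert-butyldiphenylsilyloxy)-8-hydroxygermacra-1(10)E,11(13)-dien-12,6-olide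
Product: 29 (4S,6R,7S,8R)-14,15-bis(tert-butyldiphenylsilyloxy)-8-(methacryloyloxy)germacra-1(10)E,11(13)-dien-12,6-olide
Conditions: methacrylic acid, PPh3, DIAD, toluene, 0 °C to rt
Reagents that add atoms: methacrylic acid, C=C(C)C(=O)O
Why: Mitsunobu esterification; SN2 displacement of the oxyphosphonium by methacrylate should invert C8 to the (R) configuration of the target while installing the ester.

Step 18
Reactants: 29 (4S,6R,7S,8R)-14,15-bis(tert-butyldiphenylsilyloxy)-8-(methacryloyloxy)germacra-1(10)E,11(13)-dien-12,6-olide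
Product: 30 (4S,6R,7S,8R)-14,15-dihydroxy-8-(methacryloyloxy)germacra-1(10)E,11(13)-dien-12,6-olide (target)
Conditions: HF·pyridine (excess), THF, rt
Reagents that add atoms: none
Why: Fluoride cleavage of both primary TBDPS ethers under non-basic conditions, which should avoid acyl migration and conjugate addition to the two acrylate units.

**Compound list**
1 | methyl 4,4-dimethoxybutanoate | COC(=O)CCC(OC)OC | starting material
2 | 4,4-dimethoxybutanoic acid | OC(=O)CCC(OC)OC | intermediate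
3 | (S)-4-benzyl-1,3-oxazolidin-2-one | O=C1N[C@@H](Cc2ccccc2)CO1 | starting material
4 | 4,4-dimethoxybutanoic pivalic anhydride | CC(C)(C)C(=O)OC(=O)CCC(OC)OC | intermediate
5 | (S)-4-benzyl-3-(4,4-dimethoxybutanoyl)-1,3-oxazolidin-2-one | O=C1OC[C@H](Cc2ccccc2)N1C(=O)CCC(OC)OC | intermediate
6 | (S)-4-benzyl-3-[(2S)-2-(2,2-dimethoxyethyl)pent-4-enoyl]-1,3-oxazolidin-2-one | O=C1OC[C@H](Cc2ccccc2)N1C(=O)[C@@H](CC=C)CC(OC)OC | intermediate
7 | (2S)-2-(2,2-dimethoxyethyl)pent-4-en-1-ol | OC[C@@H](CC=C)CC(OC)OC | intermediate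
8 | tert-butyl{[(2S)-2-(2,2-dimethoxyethyl)pent-4-en-1-yl]oxy}diphenylsilane | C=CC[C@H](CO[Si](c1ccccc1)(c1ccccc1)C(C)(C)C)CC(OC)OC | intermediate
9 | B-alkyl-9-borabicyclo[3.3.1]nonane adduct of 8 (boron on C1) | C1CC2CCCC(C1)B2CCC[C@H](CO[Si](c1ccccc1)(c1ccccc1)C(C)(C)C)CC(OC)OC | intermediate
10 | (4S)-4-[(tert-butyldiphenylsilyloxy)methyl]-6,6-dimethoxyhexan-1-ol | OCCC[C@H](CO[Si](c1ccccc1)(c1ccccc1)C(C)(C)C)CC(OC)OC | intermediate
11 | (4S)-4-[(tert-butyldiphenylsilyloxy)methyl]-6,6-dimethoxyhexanal | O=CCC[C@H](CO[Si](c1ccccc1)(c1ccccc1)C(C)(C)C)CC(OC)OC | intermediate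
12 | methyl 4-chloro-4-oxobutanoate | COC(=O)CCC(=O)Cl | starting material
13 | bis(trimethylsilyl)acetylene | C[Si](C)(C)C#C[Si](C)(C)C | starting material
14 | methyl 4-oxo-6-(trimethylsilyl)hex-5-ynoate | COC(=O)CCC(=O)C#C[Si](C)(C)C | intermediate
15 | methyl (4S)-4-hydroxy-6-(trimethylsilyl)hex-5-ynoate | COC(=O)CC[C@H](O)C#C[Si](C)(C)C | intermediate
16 | (5S)-5-[(trimethylsilyl)ethynyl]oxolan-2-one | C[Si](C)(C)C#C[C@@H]1CCC(=O)O1 | intermediate
17 | aldol adduct of 16 and 11 (β-hydroxy lactone, mixture at the two new centres) | O=C1O[C@H](C#C[Si](C)(C)C)CC1C(O)CC[C@H](CO[Si](c2ccccc2)(c2ccccc2)C(C)(C)C)CC(OC)OC | intermediate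
18 | methanesulfonate of 17 | O=C1O[C@H](C#C[Si](C)(C)C)CC1C(OS(C)(=O)=O)CC[C@H](CO[Si](c2ccccc2)(c2ccccc2)C(C)(C)C)CC(OC)OC | intermediate
19 | (3E,5S)-3-{(4S)-4-[(tert-butyldiphenylsilyloxy)methyl]-6,6-dimethoxyhexylidene}-5-[(trimethylsilyl)ethynyl]oxolan-2-one | O=C1O[C@H](C#C[Si](C)(C)C)C/C1=C\CC[C@H](CO[Si](c2ccccc2)(c2ccccc2)C(C)(C)C)CC(OC)OC | intermediate
20 | (2E,6S)-6-[(tert-butyldiphenylsilyloxy)methyl]-2-[(2S)-2-hydroxy-4-(trimethylsilyl)but-3-yn-1-yl]-8,8-dimethoxyoct-2-en-1-ol | C[Si](C)(C)C#C[C@@H](O)C/C(CO)=C\CC[C@H](CO[Si](c1ccccc1)(c1ccccc1)C(C)(C)C)CC(OC)OC | intermediate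
21 | (2E,6S)-6-[(tert-butyldiphenylsilyloxy)methyl]-2-[(2S)-2-hydroxybut-3-yn-1-yl]-8,8-dimethoxyoct-2-en-1-ol | C#C[C@@H](O)C/C(CO)=C\CC[C@H](CO[Si](c1ccccc1)(c1ccccc1)C(C)(C)C)CC(OC)OC | intermediate
22 | (2E,6S)-6-[(tert-butyldiphenylsilyloxy)methyl]-2-[(2S)-5-(dicyclohexylamino)-2-hydroxypent-3-yn-1-yl]-8,8-dimethoxyoct-2-en-1-ol | C1CCCCC1N(CC#C[C@@H](O)C/C(CO)=C\CC[C@H](CO[Si](c2ccccc2)(c2ccccc2)C(C)(C)C)CC(OC)OC)C1CCCCC1 | intermediate
23 | (2E,6S)-6-[(tert-butyldiphenylsilyloxy)methyl]-2-[(2S)-2-hydroxypenta-3,4-dien-1-yl]-8,8-dimethoxyoct-2-en-1-ol | C=C=C[C@@H](O)C/C(CO)=C\CC[C@H](CO[Si](c1ccccc1)(c1ccccc1)C(C)(C)C)CC(OC)OC | intermediate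
24 | 14-O-TBDPS ether of 23 (free C8 hydroxyl) | C=C=C[C@@H](O)C/C(CO[Si](c1ccccc1)(c1ccccc1)C(C)(C)C)=C\CC[C@H](CO[Si](c1ccccc1)(c1ccccc1)C(C)(C)C)CC(OC)OC | intermediate
25 | (3S,6E,9S)-9-(tert-butyldimethylsilyloxy)-3,7-bis[(tert-butyldiphenylsilyloxy)methyl]-1,1-dimethoxydodeca-6,10,11-triene | C=C=C[C@@H](O[Si](C)(C)C(C)(C)C)C/C(CO[Si](c1ccccc1)(c1ccccc1)C(C)(C)C)=C\CC[C@H](CO[Si](c1ccccc1)(c1ccccc1)C(C)(C)C)CC(OC)OC | intermediate
26 | (3S,6E,9S)-9-(tert-butyldimethylsilyloxy)-3,7-bis[(tert-butyldiphenylsilyloxy)methyl]dodeca-6,10,11-trienal | C=C=C[C@@H](O[Si](C)(C)C(C)(C)C)C/C(CO[Si](c1ccccc1)(c1ccccc1)C(C)(C)C)=C\CC[C@H](CO[Si](c1ccccc1)(c1ccccc1)C(C)(C)C)CC=O | intermediate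
27 | (4S,6R,7S,8S)-8-(tert-butyldimethylsilyloxy)-14,15-bis(tert-butyldiphenylsilyloxy)germacra-1(10)E,11(13)-dien-12,6-olide | CC(C)(C)[Si](C)(C)O[C@H]1C/C(CO[Si](c3ccccc3)(c3ccccc3)C(C)(C)C)=C\CC[C@H](CO[Si](c3ccccc3)(c3ccccc3)C(C)(C)C)C[C@H]2OC(=O)C(=C)[C@H]12 | intermediate
28 | (4S,6R,7R,8S)-14,15-bis(tert-butyldiphenylsilyloxy)-8-hydroxygermacra-1(10)E,11(13)-dien-12,6-olide | O[C@H]1C/C(CO[Si](c3ccccc3)(c3ccccc3)C(C)(C)C)=C\CC[C@H](CO[Si](c3ccccc3)(c3ccccc3)C(C)(C)C)C[C@H]2OC(=O)C(=C)[C@H]12 | intermediate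
29 | (4S,6R,7S,8R)-14,15-bis(tert-butyldiphenylsilyloxy)-8-(methacryloyloxy)germacra-1(10)E,11(13)-dien-12,6-olide | C=C(C)C(=O)O[C@@H]1C/C(CO[Si](c3ccccc3)(c3ccccc3)C(C)(C)C)=C\CC[C@H](CO[Si](c3ccccc3)(c3ccccc3)C(C)(C)C)C[C@H]2OC(=O)C(=C)[C@H]12 | intermediate
30 | (4S,6R,7S,8R)-14,15-dihydroxy-8-(methacryloyloxy)germacra-1(10)E,11(13)-dien-12,6-olide | C=C(C)C(=O)O[C@@H]1C/C(CO)=C\CC[C@H](CO)C[C@H]2OC(=O)C(=C)[C@H]12 | target

**Totals**
Total step count: 18. Longest linear sequence: 16 steps (steps 1–7, then 10–18).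

**Steps most likely to fail**

Step 15. The [2+2+1] may fail in several ways: intermolecular coupling and chain growth instead of ring closure, coupling at the terminal allene bond (a twelve-membered alkylidene lactone), cis ring fusion, or reaction on the other allene face. The fallback uses known reaction types, sets out from 25 and returns at 27. The allene of 25 is haloborated with B-bromo-9-BBN (CH2Cl2, −78 °C; bromine to the central carbon, boron to the CH2 terminus) to give the 2-bromoallyl borane F1. F1 is oxidised in the same flask (NaBO3·4H2O) to the 2-bromoallylic alcohol F2. Appel bromination (CBr4, PPh3) gives the dibromide F3, and acetal hydrolysis (PPTS, wet acetone) gives the bromoallyl bromide aldehyde F4. An intramolecular Nozaki–Hiyama–Kishi allylation (CrCl2, THF, high dilution) should close the ten-membered ring through C7 to the anti bromohydrin F5; the allylchromium equilibrates, so the alkene geometry of F4 does not matter. Palladium-catalysed cyclocarbonylation of the 2-bromo homoallylic alcohol (Pd(PPh3)4, CO 1 atm, K2CO3, THF, 65 °C) then forms C11–C12 and the lactone, giving 27.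

Step 17. The activated C8 oxyphosphonium may eliminate toward C9 (conjugation with C1=C10) or toward C7 instead of undergoing SN2 inversion at this hindered ring position, and the phosphine may add reversibly to the methylene lactone. The fallback sets out from 28 and returns at 29. The alcohol 28 is converted into its chloromethanesulfonate F6 (ClCH2SO2Cl, pyridine, 0 °C), a small and very reactive leaving group. F6 is displaced with inversion by caesium methacrylate and 18-crown-6 in toluene at 40 °C, an ionic SN2 without phosphine or betaine base, to give 29.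

Step 16. A primary TBDPS group may be lost in competition with the slow cleavage of the hindered secondary TBS ether, or the TBS ether may not cleave fully. The fallback changes the C8 protecting group to one removed oxidatively; it sets out from 23 and returns at 28. Compound 23 is silylated with TBDPSCl alone and 24 is isolated. Its C8 hydroxyl is etherified (NaH, PMBCl, Bu4NI, DMF) to the p-methoxybenzyl ether F7. Acetal hydrolysis (PPTS, wet acetone) gives the aldehyde F8, and the conditions of step 15 give the PMB-protected lactone F9. DDQ (CH2Cl2, pH 7 buffer) then removes only the PMB group to give 28.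

**Further compounds**
F1 | step 15 | 2-bromoallyl-9-BBN from bromoboration of 25 (boron on C13, bromine on C11) | C1CC2CCCC(C1)B2C/C(Br)=C\[C@@H](O[Si](C)(C)C(C)(C)C)C/C(CO[Si](c1ccccc1)(c1ccccc1)C(C)(C)C)=C\CC[C@H](CO[Si](c1ccccc1)(c1ccccc1)C(C)(C)C)CC(OC)OC
F2 | step 15 | (E)-2-bromoallylic alcohol (hydroxyl on C13, bromine on C11, C6 dimethyl acetal) | OC/C(Br)=C\[C@@H](O[Si](C)(C)C(C)(C)C)C/C(CO[Si](c1ccccc1)(c1ccccc1)C(C)(C)C)=C\CC[C@H](CO[Si](c1ccccc1)(c1ccccc1)C(C)(C)C)CC(OC)OC
F3 | step 15 | (E)-2-bromoallylic bromide (C6 dimethyl acetal) | BrC/C(Br)=C\[C@@H](O[Si](C)(C)C(C)(C)C)C/C(CO[Si](c1ccccc1)(c1ccccc1)C(C)(C)C)=C\CC[C@H](CO[Si](c1ccccc1)(c1ccccc1)C(C)(C)C)CC(OC)OC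
F4 | step 15 | (E)-2-bromoallylic bromide with free C6 aldehyde | BrC/C(Br)=C\[C@@H](O[Si](C)(C)C(C)(C)C)C/C(CO[Si](c1ccccc1)(c1ccccc1)C(C)(C)C)=C\CC[C@H](CO[Si](c1ccccc1)(c1ccccc1)C(C)(C)C)CC=O
F5 | step 15 | ten-membered 6-hydroxy-7-(1-bromovinyl) carbocycle (anti bromohydrin) | CC(C)(C)[Si](C)(C)O[C@H]1C/C(CO[Si](c2ccccc2)(c2ccccc2)C(C)(C)C)=C\CC[C@H](CO[Si](c2ccccc2)(c2ccccc2)C(C)(C)C)C[C@@H](O)[C@@H]1C(Br)=C
F6 | step 17 | 8-O-chloromethanesulfonate of 28 | ClCS(=O)(=O)O[C@H]1C/C(CO[Si](c3ccccc3)(c3ccccc3)C(C)(C)C)=C\CC[C@H](CO[Si](c3ccccc3)(c3ccccc3)C(C)(C)C)C[C@H]2OC(=O)C(=C)[C@H]12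
F7 | step 16 | 8-O-(4-methoxybenzyl) ether of 24 | C=C=C[C@@H](OCc1ccc(OC)cc1)C/C(CO[Si](c1ccccc1)(c1ccccc1)C(C)(C)C)=C\CC[C@H](CO[Si](c1ccccc1)(c1ccccc1)C(C)(C)C)CC(OC)OC
F8 | step 16 | 8-O-(4-methoxybenzyl) allenyl aldehyde | C=C=C[C@@H](OCc1ccc(OC)cc1)C/C(CO[Si](c1ccccc1)(c1ccccc1)C(C)(C)C)=C\CC[C@H](CO[Si](c1ccccc1)(c1ccccc1)C(C)(C)C)CC=O
F9 | step 16 | 8-O-(4-methoxybenzyl) analogue of 27 | COc1ccc(CO[C@H]2C/C(CO[Si](c4ccccc4)(c4ccccc4)C(C)(C)C)=C\CC[C@H](CO[Si](c4ccccc4)(c4ccccc4)C(C)(C)C)C[C@H]3OC(=O)C(=C)[C@H]23)cc1
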